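# Proposed total synthesis of CNP0077405.2 (compound 19)

## Analysis of the target

- **Skeleton and locants.** Compound 19 is a 5,10-seco-clerodane-type diterpenoid built on a trans-fused bicyclo[5.3.0]decane. The locants used for every intermediate are: cyclopentane C1 (ring-fusion CH), C2 (CH2), C3 (CHOH), C4 (CMe2), C5 (ring-fusion C–OH); cycloheptanone C1, C5, C6, C7, C8 (CHMe, methyl C17), C9 (quaternary, methyl C20 and chain C11–C12), C10 (C=O); butenolide C13–C16, attached through C13.
- **Stereocentres.** There are five, in two clusters: C1, C3, C5 on the cyclopentane and C8, C9 on the seven-membered ring, (1R,3R,5R,8R,9S). O3 is trans to O5; O5 is cis to the C1–C10 bond, which makes the ring fusion trans; the methyl groups C17 and C20 are cis and the C11 chain is trans to C17.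
- **Congestion.** The tertiary carbinol C5 sits between the quaternary C4 and the ring fusion, and the quaternary C9 sits next to the C10 ketone.
- **Sensitive groups.** The β-hydroxy ketone O–C5–C1–C10=O can undergo retro-aldol cleavage, dehydration and epimerisation at C1. The butenolide is sensitive to base, nucleophiles and hydride.
- **The feature the route is built on.** The aldol unit lies exactly on the ring-fusion bond C1–C5. Its retro-aldol opening gives a ten-membered 1,6-dione whose carbonyl carbons C5 and C10 can be joined as the tetrasubstituted alkene of a decalin.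
- **What makes it hard.** That seco-dione is almost symmetric: each carbonyl is flanked by a quaternary carbon and a methylene. A plain aldol closure can therefore run C1→C5 or C6→C10. In addition, the two stereo-clusters are too far apart to control each other.

## Retrosynthetic reasoning

**19 ⇒ 18.** The C3 hydroxyl is carried as a triethylsilyl ether. A free C3–OH next to the C5 ketone of the ring-opened stage would be a β-hydroxy ketone with a quaternary α-carbon (retro-aldol), and it could also add to C10. Only a mild desilylation is left for the end.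

**18 ⇒ 16 (key disconnection, bond C1–C5).** Cutting the ring-fusion bond as a retro-aldol turns the bicycle into the ten-membered ring 16. The cut is placed here because this one bond builds both rings of the core and both ring-fusion stereocentres, and no other bond of the skeleton does that. To remove the C1/C6 ambiguity, 16 carries a C1=C2 double bond conjugated to the C10 ketone. In the forward direction, hydride addition to C2 creates the enolate at C1 and nowhere else, and this enolate must then add across the ring to the C5 ketone.

**16 ⇒ 14 (bond C5–C10, not present in the target).** The two ketones of 16 are reconnected as the tetrasubstituted alkene of the decalin diene 14. The gain is that the ten-membered ring with its three stereocentres comes from a rigid six/six system made by cycloaddition. The forward reaction must cleave the C5=C10 bond in the presence of the C1=C2 bond and the butenolide.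

**14 ⇒ 11 + 12 (bond C12–C13).** The butenolide is attached by hydroboration of a vinyl group on C9 and sp3–sp2 cross-coupling with 12. It is introduced before the alkene cleavage because a free vinyl group would not survive that step.

**11 ⇒ 10 ⇒ 9 (C3 stereocentre).** The C3 carbinol is traced back to the dienone 9. C3 is remote from C8/C9, so the forward reduction must be reagent-controlled.

**9 ⇒ 7 (position of the ring alkene).** The linear dienone 9 comes from ketone 7 by dehydrogenation at C1–C2 followed by base-mediated alkene migration. The same C1=C2 bond that later directs the enolate makes C10–H doubly activated, so the cycloadduct alkene C5=C6 is driven into the required C5=C10 position. The stereocentre C10 of 7 is erased, so endo and exo cycloadducts converge.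

**7 ⇒ 6 ⇒ 4 + 5 (bonds C7–C8 and C9–C10).** The vinyl group is an aldehyde one step earlier (6). Ring B with C8 and C9 is cut by a Diels–Alder disconnection into the semicyclic diene 4 and the E-enal 5. The E geometry of 5 delivers the cis relation of C17 and C20, and a chiral Lewis acid has to choose the enal face.

**4 ⇒ 2 + 3 ⇒ 1.** The diene comes from the symmetrical dione 1 by mono-enol triflate formation and vinylation. The quaternary C4 allows enolisation only toward C10.

## Alternatives that were turned down

**Alternative 1: (textbook) stepwise annulation.** The seven-membered ring would be closed onto a preformed cyclopentane by ring-closing metathesis at C8=C9 to give the bicyclic enone A1. C8 and C9 would then be set by conjugate methylation at C8 and alkylation of the resulting enolate at C9. It was turned down for three reasons. The two new centres lie on a flexible cycloheptenone and are 1,4- and 1,5-related to C1/C5, so no element of A1 controls their configuration relative to the cyclopentane. The fully substituted enolate must be alkylated with an unactivated two-carbon electrophile next to a ketone whose other α-carbon (C1) carries a β-leaving hydroxyl. The sequence is long and linear and builds the core one bond at a time.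

**Alternative 2: base-mediated transannular aldol of the saturated seco-dione A2.** This is the biomimetic version: A2 would come from cleavage of a C5=C10 octalin without the C1=C2 bond. It was turned down because A2 offers two enolisable methylenes (C1 and C6) and two equally hindered ketones, so closure C6→C10 competes with C1→C5 and nothing in the substrate decides between them. The octalin precursor would also have no handle to place the alkene at C5=C10 rather than C5=C6.

**Alternative 3: intramolecular (4+3) cycloaddition.** An oxyallyl cation (C9–C10–C1) would add to a tethered 1-alkoxy diene (C5–C8) to give the hydroazulenone A3, forming C1–C5 and C8–C9 and four stereocentres at once. It was turned down because both new bonds would be made at fully substituted termini (C9 and C5). The compact and extended transition states and the two diene faces would not be differentiated in a predictable way, and the acyclic precursor would need as many steps as the decalin route.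

Key step: step 10

## Route

Assumption: the facial sense of the oxazaborolidinium catalyst in step 3 is taken from the formyl C–H···O binding model for α-substituted enals; if the sense were opposite, the enantiomeric catalyst would be used with no other change.

**Step 1**
Reactants: 1 2,2-dimethylcyclohexane-1,3-dione
Product: 2 6,6-dimethyl-5-oxocyclohex-1-en-1-yl trifluoromethanesulfonate
Conditions: KN(SiMe3)2 (1.0 equiv), THF, −78 °C; PhNTf2, −78 → 0 °C
Reagents that add atoms: N-phenylbis(trifluoromethanesulfonimide), O=S(=O)(N(c1ccccc1)S(=O)(=O)C(F)(F)F)C(F)(F)F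
Why: Enol triflate formation; one equivalent of base gives the mono-enolate of the symmetrical dione, and the quaternary C4 allows enolisation only toward C10, so a single vinyl triflate should result.

**Step 2**
Reactants: 2 6,6-dimethyl-5-oxocyclohex-1-en-1-yl trifluoromethanesulfonate; 3 2-ethenyl-4,4,5,5-tetramethyl-1,3,2-dioxaborolane
Product: 4 3-ethenyl-2,2-dimethylcyclohex-3-en-1-one
Conditions: Pd(PPh3)4 (5 mol %), K3PO4, 1,4-dioxane/H2O, 70 °C
Reagents that add atoms: none
Why: Suzuki–Miyaura coupling of an alkenyl triflate with a vinylboronate; zerovalent palladium inserts into the C–O bond and the coupling gives the semicyclic diene C10=C5–C6=C7 without touching the hindered ketone.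

**Step 3**
Reactants: 4 3-ethenyl-2,2-dimethylcyclohex-3-en-1-one; 5 (E)-2-methylbut-2-enal
Product: 6 (1S,2R,8aR)-1,2,5,5-tetramethyl-6-oxo-1,2,3,5,6,7,8,8a-octahydronaphthalene-1-carbaldehyde
Conditions: (S)-2-(o-tolyl)-CBS-oxazaborolidine (20 mol %), AlBr3 (16 mol %), CH2Cl2, −78 → −40 °C
Reagents that add atoms: none
Why: Chiral Lewis acid catalysed Diels–Alder reaction; the electrophilic β-carbon of the enal (C8) bonds to the unsubstituted diene terminus C7 and the α-carbon (C9) to C10, the usual sense for 1-vinylcyclohexenes, and the gem-dimethyl group at C4 holds the diene s-cis. The E geometry of 5 sets C17 and C20 cis, and the catalyst should expose the re face at the α-carbon to give (8R,9S). Endo or exo approach changes only C10, which is erased in step 5.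

**Step 4**
Reactants: 6 (1S,2R,8aR)-1,2,5,5-tetramethyl-6-oxo-1,2,3,5,6,7,8,8a-octahydronaphthalene-1-carbaldehyde
Product: 7 (4aS,5S,6R)-5-ethenyl-1,1,5,6-tetramethyl-3,4,4a,5,6,7-hexahydronaphthalen-2(1H)-one
Conditions: Ph3PCH3Br, KOtBu, THF, 0 → 20 °C
Reagents that add atoms: methyltriphenylphosphonium bromide, [Br-].C[P+](c1ccccc1)(c1ccccc1)c1ccccc1
Why: Wittig methylenation; the non-enolisable neopentyl aldehyde reacts far faster than the ketone flanked by the quaternary C4, and no stereocentre is at risk.

**Step 5**
Reactants: 7 (4aS,5S,6R)-5-ethenyl-1,1,5,6-tetramethyl-3,4,4a,5,6,7-hexahydronaphthalen-2(1H)-one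
Product: 9 (5S,6R)-5-ethenyl-1,1,5,6-tetramethyl-5,6,7,8-tetrahydronaphthalen-2(1H)-one, via enone 8 (not isolated)
Conditions: IBX, 4-methoxypyridine N-oxide, DMSO, 25 → 45 °C; then DBU, toluene, 60 °C
Reagents that add atoms: none
Why: IBX dehydrogenation of the ketone can only introduce C1=C2 because C4 is quaternary. In enone 8, C10–H is γ to the enone and allylic to C5=C6, so DBU removes it and reprotonation at C6 should give the linearly conjugated dienone as the thermodynamic sink. Both C10 epimers of 7 converge on 9.

**Step 6**
Reactants: 9 (5S,6R)-5-ethenyl-1,1,5,6-tetramethyl-5,6,7,8-tetrahydronaphthalen-2(1H)-one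
Product: 10 (2R,5S,6R)-5-ethenyl-1,1,5,6-tetramethyl-1,2,5,6,7,8-hexahydronaphthalen-2-ol
Conditions: (S)-2-methyl-CBS-oxazaborolidine (0.3 equiv), catecholborane, toluene, −78 °C; aq. NaOH work-up
Reagents that add atoms: none
Why: Corey–Bakshi–Shibata reduction; with the quaternary C4 as the large group and the planar C2–H side as the small one, the (S)-catalyst should deliver hydride to give (3R), independent of the remote C8/C9 centres. The s-trans dienone allows only 1,2-reduction, and catecholborane leaves the vinyl group alone at this temperature.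

**Step 7**
Reactants: 10 (2R,5S,6R)-5-ethenyl-1,1,5,6-tetramethyl-1,2,5,6,7,8-hexahydronaphthalen-2-ol
Product: 11 triethyl{[(2R,5S,6R)-5-ethenyl-1,1,5,6-tetramethyl-1,2,5,6,7,8-hexahydronaphthalen-2-yl]oxy}silane
Conditions: Et3SiOTf, 2,6-lutidine, CH2Cl2, −78 °C
Reagents that add atoms: triethylsilyl trifluoromethanesulfonate, CC[Si](CC)(CC)OS(=O)(=O)C(F)(F)F
Why: Silylation under buffered basic conditions avoids ionisation of the dienol (methyl shift and aromatisation). The ether later prevents retro-aldol cleavage at C3–C4 and addition of O3 to C10.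

**Step 8**
Reactants: 11 triethyl{[(2R,5S,6R)-5-ethenyl-1,1,5,6-tetramethyl-1,2,5,6,7,8-hexahydronaphthalen-2-yl]oxy}silane; 12 4-bromofuran-2(5H)-one
Product: 14 4-{2-[(1S,2R,6R)-1,2,5,5-tetramethyl-6-(triethylsilyloxy)-1,2,3,4,5,6-hexahydronaphthalen-1-yl]ethyl}furan-2(5H)-one, via alkylborane 13 (not isolated)
Conditions: 9-BBN dimer, THF, 0 → 25 °C; then 12, PdCl2(dppf) (5 mol %), AsPh3, aq. K3PO4, DMF, 25 → 45 °C
Reagents that add atoms: none
Why: 9-BBN hydroborates the monosubstituted vinyl group at C12 much faster than the ring diene. B-alkyl Suzuki–Miyaura coupling with the vinylogous acyl bromide then forms C12–C13 and installs the complete butenolide.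

**Step 9**
Reactants: 14 4-{2-[(1S,2R,6R)-1,2,5,5-tetramethyl-6-(triethylsilyloxy)-1,2,3,4,5,6-hexahydronaphthalen-1-yl]ethyl}furan-2(5H)-one
Product: 16 4-{2-[(1S,2R,7R,8Z)-1,2,6,6-tetramethyl-5,10-dioxo-7-(triethylsilyloxy)cyclodec-8-en-1-yl]ethyl}furan-2(5H)-one, via ozonide 15 (not isolated)
Conditions: O3 (1.0 equiv, as a titrated CH2Cl2 solution), CH2Cl2, −78 °C; then PPh3, −78 → 0 °C
Reagents that add atoms: ozone, [O-][O+]=O
Why: Ozonolysis with Criegee cleavage; ozone should add to the tetrasubstituted, most electron-rich C5=C10 end of the diene. The C1=C2 bond becomes part of an enone once the first cleavage has occurred and, like the butenolide, is then electron-poor. Cleavage of the ring-fusion bond opens the decalin to the ten-membered ring.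

**Step 10**
Reactants: 16 4-{2-[(1S,2R,7R,8Z)-1,2,6,6-tetramethyl-5,10-dioxo-7-(triethylsilyloxy)cyclodec-8-en-1-yl]ethyl}furan-2(5H)-one
Product: 18 (2R,3aR,5S,6R,8aR)-8a-hydroxy-1,1,5,6-tetramethyl-5-[2-(5-oxo-2,5-dihydrofuran-3-yl)ethyl]-2-(triethylsilyloxy)octahydroazulen-4(1H)-one, via copper enolate 17 (not isolated)
Conditions: [(Ph3P)CuH]6 (0.25 equiv, 1.5 equiv of hydride), toluene/THF, −40 → 0 °C; then aq. NH4Cl
Reagents that add atoms: none
Why: Proposed new method: hydride transfer from [(Ph3P)CuH]6 to C2 of the cis-enone gives the monovalent copper enolate 17 with the nucleophilic carbon fixed at C1 (C9 is quaternary and the C5 ketone is never enolised), and this enolate adds across the ring to the C5 ketone; the closest known reaction type is the copper hydride reductive aldol cyclisation of tethered keto-enones, combined here with the long-known transannular aldol closure of cyclodecane-1,6-diones. The new C1–C5 bond closes the cyclopentane in a 5-(enolexo)-exo-trig mode and at the same time divides the ten-membered ring to leave the cycloheptanone (7-(enolendo)-exo-trig). C1 and C5 are set together: in the closed, copper-bridged transition state the enolate oxygen and the ketone oxygen lie on the same side of the forming bond, which places O5 and C10 cis on the cyclopentane and therefore gives the trans ring fusion. The choice between the two trans-fused pairs is made by the C3 silyl ether: the six-membered copper chelate should be built on the cyclopentane face opposite to OSiEt3, which is the (1R,5R) arrangement with O5 trans to O3. The step needs regioselectivity (C1 against C6 as nucleophile), secured by the position of the C1=C2 bond. It also needs chemoselectivity for the β-monosubstituted enone over the β,β-disubstituted butenolide and the saturated ketone, which the much faster conjugate hydride transfer to the enone should provide. The Thorpe–Ingold effect of C4 and the short C1···C5 distance across the ring favour closure over simple protonation of the enolate.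

**Step 11**
Reactants: 18 (2R,3aR,5S,6R,8aR)-8a-hydroxy-1,1,5,6-tetramethyl-5-[2-(5-oxo-2,5-dihydrofuran-3-yl)ethyl]-2-(triethylsilyloxy)octahydroazulen-4(1H)-one
Product: 19 (2R,3aR,5S,6R,8aR)-2,8a-dihydroxy-1,1,5,6-tetramethyl-5-[2-(5-oxo-2,5-dihydrofuran-3-yl)ethyl]octahydroazulen-4(1H)-one
Conditions: HF·pyridine, pyridine, THF, 0 → 20 °C
Reagents that add atoms: none
Why: Fluoride-mediated cleavage of the triethylsilyl ether under buffered, non-basic conditions should spare the β-hydroxy ketone (no retro-aldol, no epimerisation at C1) and the butenolide.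

## Compound list

1 | 2,2-dimethylcyclohexane-1,3-dione | CC1(C)C(=O)CCCC1=O | starting material
2 | 6,6-dimethyl-5-oxocyclohex-1-en-1-yl trifluoromethanesulfonate | CC1(C)C(=O)CCC=C1OS(=O)(=O)C(F)(F)F | intermediate
3 | 2-ethenyl-4,4,5,5-tetramethyl-1,3,2-dioxaborolane | C=CB1OC(C)(C)C(C)(C)O1 | starting material
4 | 3-ethenyl-2,2-dimethylcyclohex-3-en-1-one | CC1(C)C(=O)CCC=C1C=C | intermediate
5 | (E)-2-methylbut-2-enal | C/C=C(\C)C=O | starting material
6 | (1S,2R,8aR)-1,2,5,5-tetramethyl-6-oxo-1,2,3,5,6,7,8,8a-octahydronaphthalene-1-carbaldehyde (endo adduct; the C8a epimer would serve equally) | C[C@@H]1CC=C2C(C)(C)C(=O)CC[C@H]2[C@@]1(C)C=O | intermediate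
7 | (4aS,5S,6R)-5-ethenyl-1,1,5,6-tetramethyl-3,4,4a,5,6,7-hexahydronaphthalen-2(1H)-one | C[C@@H]1CC=C2C(C)(C)C(=O)CC[C@H]2[C@@]1(C)C=C | intermediate
8 | (4aS,5S,6R)-5-ethenyl-1,1,5,6-tetramethyl-4a,5,6,7-tetrahydronaphthalen-2(1H)-one (not isolated) | C[C@@H]1CC=C2C(C)(C)C(=O)C=C[C@H]2[C@@]1(C)C=C | intermediate
9 | (5S,6R)-5-ethenyl-1,1,5,6-tetramethyl-5,6,7,8-tetrahydronaphthalen-2(1H)-one | C[C@@H]1CCC2=C(C=CC(=O)C2(C)C)[C@@]1(C)C=C | intermediate
10 | (2R,5S,6R)-5-ethenyl-1,1,5,6-tetramethyl-1,2,5,6,7,8-hexahydronaphthalen-2-ol | C[C@@H]1CCC2=C(C=C[C@@H](O)C2(C)C)[C@@]1(C)C=C | intermediate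
11 | triethyl{[(2R,5S,6R)-5-ethenyl-1,1,5,6-tetramethyl-1,2,5,6,7,8-hexahydronaphthalen-2-yl]oxy}silane | C[C@@H]1CCC2=C(C=C[C@@H](O[Si](CC)(CC)CC)C2(C)C)[C@@]1(C)C=C | intermediate
12 | 4-bromofuran-2(5H)-one | BrC1=CC(=O)OC1 | starting material
13 | 9-{2-[(1S,2R,6R)-1,2,5,5-tetramethyl-6-(triethylsilyloxy)-1,2,3,4,5,6-hexahydronaphthalen-1-yl]ethyl}-9-borabicyclo[3.3.1]nonane (not isolated) | C[C@@H]1CCC2=C(C=C[C@@H](O[Si](CC)(CC)CC)C2(C)C)[C@@]1(C)CCB1C2CCCC1CCC2 | intermediate
14 | 4-{2-[(1S,2R,6R)-1,2,5,5-tetramethyl-6-(triethylsilyloxy)-1,2,3,4,5,6-hexahydronaphthalen-1-yl]ethyl}furan-2(5H)-one | C[C@@H]1CCC2=C(C=C[C@@H](O[Si](CC)(CC)CC)C2(C)C)[C@@]1(C)CCC1=CC(=O)OC1 | intermediate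
15 | secondary ozonide (1,2,4-trioxolane) of 14 across C5 and C10; the bridge may form on either face, C5 and C10 therefore left undefined (not isolated) | C[C@@H]1CCC23OOC(O2)(C=C[C@@H](O[Si](CC)(CC)CC)C3(C)C)[C@@]1(C)CCC1=CC(=O)OC1 | intermediate
16 | 4-{2-[(1S,2R,7R,8Z)-1,2,6,6-tetramethyl-5,10-dioxo-7-(triethylsilyloxy)cyclodec-8-en-1-yl]ethyl}furan-2(5H)-one | C[C@@H]1CCC(=O)C(C)(C)[C@H](O[Si](CC)(CC)CC)/C=C\C(=O)[C@@]1(C)CCC1=CC(=O)OC1 | intermediate
17 | copper enolate of the C10 ketone (C10–O–Cu, C10=C1; phosphine ligands omitted, enolate geometry not assigned; not isolated) | C[C@@H]1CCC(=O)C(C)(C)[C@H](O[Si](CC)(CC)CC)CC=C(O[Cu])[C@@]1(C)CCC1=CC(=O)OC1 | intermediate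
18 | (2R,3aR,5S,6R,8aR)-8a-hydroxy-1,1,5,6-tetramethyl-5-[2-(5-oxo-2,5-dihydrofuran-3-yl)ethyl]-2-(triethylsilyloxy)octahydroazulen-4(1H)-one | C[C@@H]1CC[C@@]2(O)[C@@H](C[C@@H](O[Si](CC)(CC)CC)C2(C)C)C(=O)[C@@]1(C)CCC1=CC(=O)OC1 | intermediate
19 | (2R,3aR,5S,6R,8aR)-2,8a-dihydroxy-1,1,5,6-tetramethyl-5-[2-(5-oxo-2,5-dihydrofuran-3-yl)ethyl]octahydroazulen-4(1H)-one | C[C@@H]1CC[C@@]2(O)[C@@H](C[C@@H](O)C2(C)C)C(=O)[C@@]1(C)CCC1=CC(=O)OC1 | target

## Step count and least certain steps

Total step count: 11. Longest linear sequence: 11 steps (1 → 19).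

**Step 10 (key step, Proposed new method).** Three processes may interfere: protonation of the copper enolate before it closes the ring, formation of the cis-fused ketol or the other trans-fused pair if the copper chelate does not form on the face opposite to OSiEt3, and Michael addition of the enolate to the butenolide. The fallback uses known chemistry and sets out from 16. Conjugate hydrosilylation of the enone with Et3SiH and RhCl(PPh3)3 should give the regiodefined triethylsilyl enol ether F1, which can be purified. Treatment of F1 with TiCl4 in CH2Cl2 at −78 °C (intramolecular Mukaiyama aldol addition to the C5 ketone through an open transition state) and aqueous work-up returns to the route at 18. The nucleophilic carbon is again fixed at C1, and the different transition-state geometry gives a second chance for the ring-fusion configuration.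

**Step 3.** The hindered diene and the trisubstituted enal may react slowly with the chiral catalyst, and the face selection or the orientation of addition may be incomplete. The fallback sets out from 4 and 5. Cycloaddition promoted by EtAlCl2 in CH2Cl2 should give 6 together with its enantiomer F2. Condensation of the mixture with (1R,2R)-N,N'-dimethyl-1,2-diphenylethane-1,2-diamine over molecular sieves gives the diastereomeric aminals F3 (from 6) and F4 (from F2), which are separated by chromatography. Mild aqueous acid hydrolysis of F3 returns to the route at 6.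

**Step 9.** Ozone may attack C1=C2 competitively, may stop at epoxidation of the hindered tetrasubstituted alkene, or may over-oxidise the product. The fallback sets out from 14. Dimethyldioxirane in acetone at −20 °C should epoxidise the most substituted double bond to the vinyl epoxide F5. Periodic acid (H5IO6) in aqueous THF opens the epoxide to the glycol and cleaves it in the same flask, returning to the route at 16.

**Step 6.** Both groups flanking the C3 carbonyl are demanding (quaternary C4, dienyl C2), so facial discrimination by the catalyst may be poor. The fallback replaces asymmetric induction by separation and recycling and sets out from 9. Luche reduction (NaBH4, CeCl3, MeOH, −40 °C) gives 10 together with its C3 epimer F6. The two are separated, and F6 is oxidised back to 9 with MnO2 and resubmitted; the route is rejoined at 10.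

## Further compounds

F1 | step 10 | 4-{2-[(1S,2R,7R)-1,2,6,6-tetramethyl-5-oxo-7,10-bis(triethylsilyloxy)cyclodec-9-en-1-yl]ethyl}furan-2(5H)-one (silyl enol ether C10=C1, geometry not assigned) | C[C@@H]1CCC(=O)C(C)(C)[C@H](O[Si](CC)(CC)CC)CC=C(O[Si](CC)(CC)CC)[C@@]1(C)CCC1=CC(=O)OC1
F2 | step 3 | (1R,2S,8aS)-1,2,5,5-tetramethyl-6-oxo-1,2,3,5,6,7,8,8a-octahydronaphthalene-1-carbaldehyde | C[C@H]1CC=C2C(C)(C)C(=O)CC[C@@H]2[C@]1(C)C=O
F3 | step 3 | (4aR,5S,6R)-5-[(4R,5R)-1,3-dimethyl-4,5-diphenylimidazolidin-2-yl]-1,1,5,6-tetramethyl-3,4,4a,5,6,7-hexahydronaphthalen-2(1H)-one (aminal of 6) | C[C@@H]1CC=C2C(C)(C)C(=O)CC[C@H]2[C@@]1(C)C1N(C)[C@H](c2ccccc2)[C@@H](c2ccccc2)N1C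
F4 | step 3 | (4aS,5R,6S)-5-[(4R,5R)-1,3-dimethyl-4,5-diphenylimidazolidin-2-yl]-1,1,5,6-tetramethyl-3,4,4a,5,6,7-hexahydronaphthalen-2(1H)-one (aminal of F2) | C[C@H]1CC=C2C(C)(C)C(=O)CC[C@@H]2[C@]1(C)C1N(C)[C@H](c2ccccc2)[C@@H](c2ccccc2)N1C
F5 | step 9 | 5,10-epoxide of 14 (oxirane drawn on the face of the C20 methyl group; the other face would serve equally) | C[C@@H]1CC[C@]23O[C@]2(C=C[C@@H](O[Si](CC)(CC)CC)C3(C)C)[C@@]1(C)CCC1=CC(=O)OC1
F6 | step 6 | (2S,5S,6R)-5-ethenyl-1,1,5,6-tetramethyl-1,2,5,6,7,8-hexahydronaphthalen-2-ol | C[C@@H]1CCC2=C(C=C[C@H](O)C2(C)C)[C@@]1(C)C=C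
A1 | alternative 1 | (2R,3aR,8aR)-8a-hydroxy-1,1,5-trimethyl-2-(triethylsilyloxy)-2,3,3a,7,8,8a-hexahydroazulen-4(1H)-one | CC1=CCC[C@@]2(O)[C@@H](C[C@@H](O[Si](CC)(CC)CC)C2(C)C)C1=O
A2 | alternative 2 | 4-{2-[(1S,2R,7R)-1,2,6,6-tetramethyl-5,10-dioxo-7-(triethylsilyloxy)cyclodecyl]ethyl}furan-2(5H)-one | C[C@@H]1CCC(=O)C(C)(C)[C@H](O[Si](CC)(CC)CC)CCC(=O)[C@@]1(C)CCC1=CC(=O)OC1
A3 | alternative 3 | (2R,3aR,5S,6R,8aR)-5-ethenyl-8a-methoxy-1,1,5,6-tetramethyl-2-(triethylsilyloxy)-2,3,3a,5,6,8a-hexahydroazulen-4(1H)-one | C[C@@H]1C=C[C@@]2(OC)[C@@H](C[C@@H](O[Si](CC)(CC)CC)C2(C)C)C(=O)[C@@]1(C)C=C
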